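**Retrosynthetic overview**

1. Target 22 comes from allylic alcohol 21 by oxidation. 21 comes from diol-lactone 15 by α-methylenation and two ordered acylations (O9 methacrylate first, then O6 angelate).
2. 15 comes from bis(allylboronate) 8 and lactone aldehyde 12 in one flask: a double allylboration makes C5–C6, then C9–C10, and closes the cyclohexane. The γ-lactone ring is already present in 12 (ring order: lactone in step 6, carbocycle in step 7).
3. Enabling feature: the ring carbinol carbons C6 and C9 sit 1,4 across the six-membered ring, and each is homoallylic to an alkene on its ring neighbour (C4=C15 on C5, C1=C2 on C10). The carbocycle is therefore the double-allylation retron of a 1,4-dialdehyde and a hexa-2,4-diene-1,6-diyl bis(boronate).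
4. 8 comes from 1 and 2 (Baylis–Hillman-type adduct, double allylic borylation). 12 comes from 9 and 10 (proline cross-aldol, lactonisation).

Key step: step 7

Remark (assumption): elemane locants are used throughout (C10 quaternary, then C5, C6, C7, C8, C9 around the ring; C11–C13 lactone carbons; C1=C2 vinyl; C3/C4/C15 propenal unit; C14 methyl). (E)-4-Acetoxy-2-methylbut-2-enal and 2,2-dimethoxyacetaldehyde are taken as commercial.

**Route**

Step 1
Reactants: 1 (2E)-3-methyl-4-oxobut-2-en-1-yl acetate; 2 methyl prop-2-ynoate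
Product: 4 methyl 2-[(2E)-4-(acetyloxy)-1-hydroxy-2-methylbut-2-en-1-yl]prop-2-enoate (racemic at the carbinol), via vinylalane 3 (not isolated)
Conditions: i-Bu2AlH, NMO, THF, 0 °C; 2, 0 °C; then 1, 0 → 23 °C; aqueous work-up
Reagents that add atoms: none
Why: Vinylalumination: hydroalumination of 2 gives the α-alumino acrylate 3, which adds 1,2 to the enal to give a Morita–Baylis–Hillman-type adduct; the carbinol centre is erased in step 3, so no stereocontrol is needed, and the (E) alkene of 1 is untouched.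

Step 2
Reactants: 4 methyl 2-[(2E)-4-(acetyloxy)-1-hydroxy-2-methylbut-2-en-1-yl]prop-2-enoate
Product: 5 methyl 2-[(2E)-1,4-bis(acetyloxy)-2-methylbut-2-en-1-yl]prop-2-enoate (racemic)
Conditions: Ac2O, pyridine, DMAP (cat.), CH2Cl2, 0 → 23 °C
Reagents that add atoms: acetic anhydride, CC(=O)OC(C)=O
Why: DMAP-catalysed acetylation turns the doubly allylic alcohol into the second allylic leaving group.

Step 3
Reactants: 5 methyl 2-[(2E)-1,4-bis(acetyloxy)-2-methylbut-2-en-1-yl]prop-2-enoate
Product: 6 methyl (2E,4E)-4-methyl-6-(4,4,5,5-tetramethyl-1,3,2-dioxaborolan-2-yl)-2-[(4,4,5,5-tetramethyl-1,3,2-dioxaborolan-2-yl)methyl]hexa-2,4-dienoate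
Conditions: B2pin2 (2.4 equiv), Pd2(dba)3 (2.5 mol %), DMSO, 50 °C
Reagents that add atoms: bis(pinacolato)diboron, CC1(C)OB(OC1(C)C)B1OC(C)(C)C(C)(C)O1
Why: Miyaura-type borylation of allylic acetates under zerovalent palladium (π-allyl intermediates): the primary acetate should give the linear (E)-allylboronate, and the Baylis–Hillman acetate the 2-(borylmethyl)enoate with the alkenyl group trans to the ester (the conjugated, favoured isomer), which places C10 cis to the CH2B carbon as step 7 requires.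

Step 4
Reactants: 6 methyl (2E,4E)-4-methyl-6-(pinacolboryl)-2-[(pinacolboryl)methyl]hexa-2,4-dienoate
Product: 7 (2E,4E)-4-methyl-6-(4,4,5,5-tetramethyl-1,3,2-dioxaborolan-2-yl)-2-[(4,4,5,5-tetramethyl-1,3,2-dioxaborolan-2-yl)methyl]hexa-2,4-dien-1-ol
Conditions: i-Bu2AlH (2.2 equiv), CH2Cl2, −78 °C; aqueous work-up
Reagents that add atoms: none
Why: Low-temperature hydride 1,2-reduction of the conjugated ester to the allylic alcohol; pinacol boronates and both alkene geometries should be unaffected.

Step 5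
Reactants: 7 (2E,4E)-4-methyl-6-(pinacolboryl)-2-[(pinacolboryl)methyl]hexa-2,4-dien-1-ol
Product: 8 tert-butyl{[(2E,4E)-4-methyl-6-(4,4,5,5-tetramethyl-1,3,2-dioxaborolan-2-yl)-2-[(4,4,5,5-tetramethyl-1,3,2-dioxaborolan-2-yl)methyl]hexa-2,4-dien-1-yl]oxy}diphenylsilane
Conditions: TBDPSCl, imidazole, CH2Cl2, 0 → 23 °C
Reagents that add atoms: tert-butyl(chloro)diphenylsilane, CC(C)(C)[Si](Cl)(c1ccccc1)c1ccccc1
Why: Imidazole-promoted silylation of the primary allylic alcohol; the acid-stable silyl ether is chosen to survive the aqueous Lewis acid of step 7.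

Step 6
Reactants: 9 methyl 4-oxobutanoate; 10 2,2-dimethoxyacetaldehyde
Product: 12 (2R,3S)-2-(dimethoxymethyl)-5-oxooxolane-3-carbaldehyde (cis), via aldol adduct 11 (not isolated)
Conditions: L-proline (20 mol %), DMF, 4 °C, 9 added slowly to 10 (2 equiv); then PPTS (cat.), CH2Cl2, 23 °C; used without delay
Reagents that add atoms: none
Why: Proline-catalysed enamine cross-aldol with a non-enolisable acceptor: the (E)-enamine of 9 attacks 10 through the hydrogen-bonded chair transition state to give the anti adduct (3S,4R), which sets C7 and C8, and acid then closes the γ-lactone (5-exo-trig acyl substitution), the anti relation becoming the cis-disubstituted lactone.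

Step 7
Reactants: 8 tert-butyl{[(2E,4E)-4-methyl-6-(pinacolboryl)-2-[(pinacolboryl)methyl]hexa-2,4-dien-1-yl]oxy}diphenylsilane; 12 (2R,3S)-2-(dimethoxymethyl)-5-oxooxolane-3-carbaldehyde
Product: 15 (3aR,4S,5S,6S,7R,7aR)-5-{3-[(tert-butyldiphenylsilyl)oxy]prop-1-en-2-yl}-6-ethenyl-4,7-dihydroxy-6-methylhexahydro-1-benzofuran-2(3H)-one, via borate ester 13 (not isolated), via hydroxy aldehyde 14 (not isolated)
Conditions: (S)-TRIP [(S)-3,3′-bis(2,4,6-triisopropylphenyl)-1,1′-binaphthyl-2,2′-diyl hydrogen phosphate] (10 mol %), toluene, −30 °C; then Bi(OTf)3 (5 mol %), THF/H2O (4:1), 0 → 40 °C; aqueous work-up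
Reagents that add atoms: water, O
Why: Proposed new method: in stage 1 only the less hindered boronate terminus of 8 (γ-carbon C5, one substituent) adds, under phosphoric-acid catalysis, to the only free aldehyde of 12 (C6) through a chair Zimmerman–Traxler transition state; Bi(OTf)3/water then frees the C9 aldehyde and the remaining γ,γ-disubstituted allylboronate closes the carbocycle by intramolecular allylboration (6-exo-trig attack on C9, Zimmerman–Traxler chair trans-fused to the chair of the forming ring). The closest known reaction type is the tandem allylation of 1,4-dicarbonyl compounds with diene-derived 1,2-bis(boronates), here joined to catalytic enantioselective allylboration; a hexa-2,4-diene-1,6-diyl bis(boronate) has not been used this way. C5/C6: C10 is cis to the CH2B carbon across C4=C5 (Z-crotyl type), so the chair should place the C4 substituent and O6 cis on the future ring, and (S)-TRIP is chosen to direct attack to the Si face of C6 (O6 anti to C11), which must override the substrate's own facial preference. C9/C10: the (E) geometry of C1=C10 puts O9 trans to the vinyl group, and the preferred chair should have the C8–O bond anti to the forming bond, H8 under the pseudoaxial C10 methyl, the C5 substituent equatorial and O6 a small free hydroxyl, giving O9 trans to O8 and vinyl trans to the C5 substituent. Selectivity needed: the pairing C5→C6 then C10→C9, secured by the acetal on C9 and by the low reactivity of the γ,γ-disubstituted terminus at −30 °C; and the C9/C10 face in ring closure, where the tether holds C7 gauche to the forming bond so that the Cornforth arrangement preferred by intermolecular additions (leading to the 8,9-cis diol) is unavailable.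

Step 8
Reactants: 15 (3aR,4S,5S,6S,7R,7aR)-5-{3-[(tert-butyldiphenylsilyl)oxy]prop-1-en-2-yl}-6-ethenyl-4,7-dihydroxy-6-methylhexahydro-1-benzofuran-2(3H)-one
Product: 18 (3aR,4S,5S,6S,7R,7aR)-5-{3-[(tert-butyldiphenylsilyl)oxy]prop-1-en-2-yl}-6-ethenyl-4,7-dihydroxy-6-methyl-3-methylidenehexahydro-1-benzofuran-2(3H)-one, via Mannich base 16 (not isolated), via ammonium iodide 17 (not isolated)
Conditions: LiN(i-Pr)2 (3.3 equiv), THF, −78 °C; Me2N=CH2 I, −78 → 0 °C; H2O quench; then MeI, MeOH, 23 °C; then NaHCO3 (aq.), CH2Cl2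
Reagents that add atoms: N,N-dimethylmethyleneiminium iodide, C[N+](C)=C.[I-]
Why: Eschenmoser methylenation: Mannich aminomethylation of the lactone enolate (two further equivalents of base cover the hydroxyls), N-methylation and E1cB loss of trimethylamine; no stereocentre is formed and C11 is the only enolisable position.

Step 9
Reactants: 18 (3aR,4S,5S,6S,7R,7aR)-5-{3-[(tert-butyldiphenylsilyl)oxy]prop-1-en-2-yl}-6-ethenyl-4,7-dihydroxy-6-methyl-3-methylidenehexahydro-1-benzofuran-2(3H)-one
Product: 19 (3aR,4S,5S,6S,7R,7aR)-5-{3-[(tert-butyldiphenylsilyl)oxy]prop-1-en-2-yl}-6-ethenyl-4-hydroxy-6-methyl-3-methylidene-2-oxooctahydro-1-benzofuran-7-yl 2-methylprop-2-enoate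
Conditions: methacryloyl chloride (1.1 equiv), Et3N, DMAP (cat.), CH2Cl2, −20 → 0 °C
Reagents that add atoms: methacryloyl chloride, CC(=C)C(Cl)=O
Why: DMAP-catalysed acylation should distinguish the two secondary alcohols because the C9 hydroxyl is equatorial whereas the C6 hydroxyl is axial and 1,3-diaxial to the C10 methyl group.

Step 10
Reactants: 19 (3aR,4S,5S,6S,7R,7aR)-5-{3-[(tert-butyldiphenylsilyl)oxy]prop-1-en-2-yl}-6-ethenyl-4-hydroxy-6-methyl-3-methylidene-2-oxooctahydro-1-benzofuran-7-yl 2-methylprop-2-enoate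
Product: 20 (3aR,4S,5S,6S,7R,7aR)-5-{3-[(tert-butyldiphenylsilyl)oxy]prop-1-en-2-yl}-6-ethenyl-6-methyl-3-methylidene-7-[(2-methylprop-2-enoyl)oxy]-2-oxooctahydro-1-benzofuran-4-yl (2Z)-2-methylbut-2-enoate
Conditions: angelic acid, 2,4,6-trichlorobenzoyl chloride, Et3N, toluene, 23 °C; then 19, DMAP, toluene, 70 °C
Reagents that add atoms: angelic acid, C/C=C(/C)C(=O)O
Why: Yamaguchi esterification: the mixed trichlorobenzoic anhydride of angelic acid acylates the hindered axial alcohol under DMAP catalysis, a protocol chosen because it is expected to preserve the (Z) geometry of the angelate.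

Step 11
Reactants: 20 (3aR,4S,5S,6S,7R,7aR)-5-{3-[(tert-butyldiphenylsilyl)oxy]prop-1-en-2-yl}-6-ethenyl-6-methyl-3-methylidene-7-[(2-methylprop-2-enoyl)oxy]-2-oxooctahydro-1-benzofuran-4-yl (2Z)-2-methylbut-2-enoate
Product: 21 (3aR,4S,5S,6S,7R,7aR)-6-ethenyl-5-(3-hydroxyprop-1-en-2-yl)-6-methyl-3-methylidene-7-[(2-methylprop-2-enoyl)oxy]-2-oxooctahydro-1-benzofuran-4-yl (2Z)-2-methylbut-2-enoate
Conditions: HF·pyridine, pyridine/THF, 0 → 23 °C
Reagents that add atoms: none
Why: Fluoride cleavage of the silyl ether under buffered, non-basic conditions that should leave the three esters and the α-methylene lactone alone.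

Step 12
Reactants: 21 (3aR,4S,5S,6S,7R,7aR)-6-ethenyl-5-(3-hydroxyprop-1-en-2-yl)-6-methyl-3-methylidene-7-[(2-methylprop-2-enoyl)oxy]-2-oxooctahydro-1-benzofuran-4-yl (2Z)-2-methylbut-2-enoate
Product: 22 (3aR,4S,5R,6S,7R,7aR)-6-ethenyl-6-methyl-3-methylidene-7-[(2-methylprop-2-enoyl)oxy]-2-oxo-5-(3-oxoprop-1-en-2-yl)octahydro-1-benzofuran-4-yl (2Z)-2-methylbut-2-enoate (target)
Conditions: MnO2, CH2Cl2, 23 °C
Reagents that add atoms: none
Why: MnO2 oxidises only the allylic alcohol, giving the 2-substituted acrolein without touching any stereocentre or the other functions.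

**Compound list**

1 | (2E)-3-methyl-4-oxobut-2-en-1-yl acetate | CC(=O)OC/C=C(\C)C=O | starting material
2 | methyl prop-2-ynoate | C#CC(=O)OC | starting material
3 | methyl 2-[bis(2-methylpropyl)alumanyl]prop-2-enoate | COC(=O)C(=C)[Al](CC(C)C)CC(C)C | intermediate (not isolated)
4 | methyl 2-[(2E)-4-(acetyloxy)-1-hydroxy-2-methylbut-2-en-1-yl]prop-2-enoate (racemic) | CC(=O)OC/C=C(\C)C(O)C(=C)C(=O)OC | intermediate
5 | methyl 2-[(2E)-1,4-bis(acetyloxy)-2-methylbut-2-en-1-yl]prop-2-enoate (racemic) | CC(=O)OC/C=C(\C)C(OC(C)=O)C(=C)C(=O)OC | intermediate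
6 | methyl (2E,4E)-4-methyl-6-(pinacolboryl)-2-[(pinacolboryl)methyl]hexa-2,4-dienoate | CC1(C)OB(OC1(C)C)C/C=C(\C)/C=C(/C(=O)OC)\CB1OC(C)(C)C(C)(C)O1 | intermediate
7 | (2E,4E)-4-methyl-6-(pinacolboryl)-2-[(pinacolboryl)methyl]hexa-2,4-dien-1-ol | CC1(C)OB(OC1(C)C)C/C=C(\C)/C=C(/CO)\CB1OC(C)(C)C(C)(C)O1 | intermediate
8 | tert-butyl{[(2E,4E)-4-methyl-6-(pinacolboryl)-2-[(pinacolboryl)methyl]hexa-2,4-dien-1-yl]oxy}diphenylsilane | CC1(C)OB(OC1(C)C)C/C=C(\C)/C=C(/CO[Si](c1ccccc1)(c1ccccc1)C(C)(C)C)\CB1OC(C)(C)C(C)(C)O1 | intermediate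
9 | methyl 4-oxobutanoate | COC(=O)CCC=O | starting material
10 | 2,2-dimethoxyacetaldehyde | COC(OC)C=O | starting material
11 | methyl (3S,4R)-3-formyl-4-hydroxy-5,5-dimethoxypentanoate | O=C[C@@H](CC(=O)OC)[C@@H](O)C(OC)OC | intermediate (not isolated)
12 | (2R,3S)-2-(dimethoxymethyl)-5-oxooxolane-3-carbaldehyde | O=C[C@H]1CC(=O)O[C@H]1C(OC)OC | intermediate
13 | C5–C6 mono-adduct as its C6 pinacol borate (C9 dimethyl acetal and C2 allylboronate intact; C5–C8 configured as in 15) | CC1(C)OB(OC1(C)C)C/C=C(\C)[C@H](C(=C)CO[Si](c1ccccc1)(c1ccccc1)C(C)(C)C)[C@H](OB1OC(C)(C)C(C)(C)O1)[C@H]1CC(=O)O[C@H]1C(OC)OC | intermediate (not isolated)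
14 | C6 hydroxy C9 aldehyde of the mono-adduct (in equilibrium with its C6–O–C9 lactol; C2 allylboronate intact) | CC1(C)OB(OC1(C)C)C/C=C(\C)[C@H](C(=C)CO[Si](c1ccccc1)(c1ccccc1)C(C)(C)C)[C@H](O)[C@H]1CC(=O)O[C@H]1C=O | intermediate (not isolated)
15 | (3aR,4S,5S,6S,7R,7aR)-5-{3-[(tert-butyldiphenylsilyl)oxy]prop-1-en-2-yl}-6-ethenyl-4,7-dihydroxy-6-methylhexahydro-1-benzofuran-2(3H)-one | C=C[C@@]1(C)[C@H](C(=C)CO[Si](c2ccccc2)(c2ccccc2)C(C)(C)C)[C@H](O)[C@H]2CC(=O)O[C@H]2[C@@H]1O | intermediate
16 | 3-[(dimethylamino)methyl] derivative of 15 (mixture at C3 of the benzofuranone) | C=C[C@@]1(C)[C@H](C(=C)CO[Si](c2ccccc2)(c2ccccc2)C(C)(C)C)[C@H](O)[C@H]2C(CN(C)C)C(=O)O[C@H]2[C@@H]1O | intermediate (not isolated)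
17 | 3-[(trimethylammonio)methyl] derivative of 15, iodide | C=C[C@@]1(C)[C@H](C(=C)CO[Si](c2ccccc2)(c2ccccc2)C(C)(C)C)[C@H](O)[C@H]2C(C[N+](C)(C)C)C(=O)O[C@H]2[C@@H]1O.[I-] | intermediate (not isolated)
18 | (3aR,4S,5S,6S,7R,7aR)-5-{3-[(tert-butyldiphenylsilyl)oxy]prop-1-en-2-yl}-6-ethenyl-4,7-dihydroxy-6-methyl-3-methylidenehexahydro-1-benzofuran-2(3H)-one | C=C[C@@]1(C)[C@H](C(=C)CO[Si](c2ccccc2)(c2ccccc2)C(C)(C)C)[C@H](O)[C@H]2C(=C)C(=O)O[C@H]2[C@@H]1O | intermediate
19 | 7-O-methacrylate of 18 | C=C[C@@]1(C)[C@H](C(=C)CO[Si](c2ccccc2)(c2ccccc2)C(C)(C)C)[C@H](O)[C@H]2C(=C)C(=O)O[C@H]2[C@@H]1OC(=O)C(=C)C | intermediate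
20 | 4-O-angelate 7-O-methacrylate of 18 | C=C[C@@]1(C)[C@H](C(=C)CO[Si](c2ccccc2)(c2ccccc2)C(C)(C)C)[C@H](OC(=O)/C(C)=C\C)[C@H]2C(=C)C(=O)O[C@H]2[C@@H]1OC(=O)C(=C)C | intermediate
21 | (3aR,4S,5S,6S,7R,7aR)-6-ethenyl-5-(3-hydroxyprop-1-en-2-yl)-6-methyl-3-methylidene-7-[(2-methylprop-2-enoyl)oxy]-2-oxooctahydro-1-benzofuran-4-yl (2Z)-2-methylbut-2-enoate | C=C[C@@]1(C)[C@H](C(=C)CO)[C@H](OC(=O)/C(C)=C\C)[C@H]2C(=C)C(=O)O[C@H]2[C@@H]1OC(=O)C(=C)C | intermediate
22 | (3aR,4S,5R,6S,7R,7aR)-6-ethenyl-6-methyl-3-methylidene-7-[(2-methylprop-2-enoyl)oxy]-2-oxo-5-(3-oxoprop-1-en-2-yl)octahydro-1-benzofuran-4-yl (2Z)-2-methylbut-2-enoate | C=C[C@@]1(C)[C@H](C(=C)C=O)[C@H](OC(=O)/C(C)=C\C)[C@H]2C(=C)C(=O)O[C@H]2[C@@H]1OC(=O)C(=C)C | target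

**Summary**

Total step count: 12. Longest linear sequence: 11 steps (steps 1–5, then 7–12); the second branch is step 6.

Steps most likely to fail:

1. Step 7 (proposed new method). What may go wrong: the γ,γ-disubstituted boronate terminus competes for the C6 aldehyde; the catalyst fails to override the substrate's facial bias at C6; the remaining allylboronate is protodeboronated while the acetal is opened; or ring closure runs through the alternative chair (C5 substituent axial, lactone oxygen under the C10 methyl), giving C9/C10 epimers. Fallback (known reactions, stepwise instead of domino): starting from 8 and 12, only the (S)-TRIP allylboration is run and worked up with water to give the C6 hydroxy C9 dimethyl acetal F1, which is purified free of mis-paired or wrong-face adducts. Bi(OTf)3 in wet THF at 0 °C then gives 14, isolated as its lactol. 14 is cyclised in a separate intramolecular allylboration (toluene, 60 °C, or Sc(OTf)3 at −40 °C, closed transition state), and aqueous work-up rejoins the route at 15.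

2. Step 3. What may go wrong: the π-allyl palladium intermediates of the doubly allylic acetate scramble the trisubstituted alkene geometry, borylate the distal end of the pentadienyl system, or couple allylboronate with allyl acetate. Fallback: starting from 5, a copper-catalysed γ-selective borylation (CuCl, KOAc, B2pin2, DMF, 23 °C) converts only the activated Baylis–Hillman acetate in SN2′ fashion to methyl (2E,4E)-6-(acetyloxy)-4-methyl-2-[(pinacolboryl)methyl]hexa-2,4-dienoate F2. The remaining primary allylic acetate is then borylated under the palladium conditions of step 3, rejoining the route at 6.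

3. Step 10. What may go wrong: slow acylation of the axial, shielded C6 hydroxyl and Z-to-E isomerisation of the activated angelate. Fallback: starting from 19, acylation with the small, highly electrophilic pyruvoyl chloride (pyridine, CH2Cl2, −40 °C) gives the C6 pyruvate F3. A Wittig reaction of its ketone with ethylidenetriphenylphosphorane (THF, −78 °C, salt-free), which with α-keto esters places the new methyl cis to the ester carbonyl, builds the (Z)-2-methylbut-2-enoate on the oxygen and rejoins the route at 20.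

Further compounds
F1 | step 7 | C6 hydroxy C9 dimethyl acetal mono-adduct (13 with free C6–OH) | CC1(C)OB(OC1(C)C)C/C=C(\C)[C@H](C(=C)CO[Si](c1ccccc1)(c1ccccc1)C(C)(C)C)[C@H](O)[C@H]1CC(=O)O[C@H]1C(OC)OC
F2 | step 3 | methyl (2E,4E)-6-(acetyloxy)-4-methyl-2-[(4,4,5,5-tetramethyl-1,3,2-dioxaborolan-2-yl)methyl]hexa-2,4-dienoate | CC(=O)OC/C=C(\C)/C=C(/C(=O)OC)\CB1OC(C)(C)C(C)(C)O1
F3 | step 10 | 4-O-pyruvate 7-O-methacrylate of 18 | C=C[C@@]1(C)[C@H](C(=C)CO[Si](c2ccccc2)(c2ccccc2)C(C)(C)C)[C@H](OC(=O)C(C)=O)[C@H]2C(=C)C(=O)O[C@H]2[C@@H]1OC(=O)C(=C)C
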